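The oxepane ring of the trans-fused oxepane–cyclohexane half is cut on both sides of its only unsubstituted ethano bridge C-4–C-5 (1-benzoxepine numbering), at C-3–C-4 and C-5–C-5a. One operation makes both bonds: vinylmagnesium bromide adds to aldehyde carbon C-3 and, under copper catalysis, to the enone β-carbon C-5a of enone-aldehyde 22, creating the quaternary centre anti to the C-9a ether oxygen (trans fusion). Ring-closing metathesis later zips the two vinyl groups into the oxepene. The silyl enol ether left by the conjugate addition serves to attach the hydroazulene half, built by an enantioselective Diels–Alder reaction and a one-carbon ring expansion, as allylic bromide 14.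

Key step: step 17

Remarks on the chemistry:
- Numbering in the text: right half as 1-benzoxepine (O-1, C-2 to C-9a), left half as azulene (C-1 to C-8a).
- Assumption: the (R)-oxazaborolidinium catalyst of step 2 is taken to give the (3aR,7aR)-adduct 4; should the induction be opposite, its enantiomer is used.
- SC = the (2E)-2-[(1R,3aR,6R,8aR)-1-(tert-butyldimethylsilyloxy)-1,4,4,6-tetramethyloctahydroazulen-5(1H)-ylidene]ethyl group delivered by bromide 14.

**Hydroazulene half (steps 1–10)**

Step 1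
Reactants: 1 4-methylpent-1-en-3-one
Product: 2 4-methyl-3-(triisopropylsilyloxy)penta-1,3-diene
Conditions: TIPSOTf, Et3N, CH2Cl2, 0 °C
Reagents that add atoms: triisopropylsilyl trifluoromethanesulfonate CC(C)[Si](C(C)C)(C(C)C)OS(=O)(=O)C(F)(F)F
Why: Soft enolisation (silyl triflate/amine) of a ketone whose only α-hydrogen sits on the isopropyl side should give the cross-conjugated 2-silyloxydiene as a single regioisomer.

Step 2
Reactants: 2 4-methyl-3-(triisopropylsilyloxy)penta-1,3-diene; 3 cyclopent-2-en-1-one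
Product: 4 (3aR,7aR)-4,4-dimethyl-5-(triisopropylsilyloxy)-2,3,3a,4,7,7a-hexahydro-1H-inden-1-one (cis-fused)
Conditions: (R)-oxazaborolidinium triflimide [from (R)-3,3-diphenyl-1-(2-methylphenyl)tetrahydropyrrolo[1,2-c][1,3,2]oxazaborole and HNTf2] (20 mol %), CH2Cl2, −78 → −20 °C
Reagents that add atoms: none
Why: Enantioselective Diels–Alder reaction (possibly stepwise Mukaiyama–Michael/Michael) of the cation-activated enone, in which the electron-rich dimethyl-substituted diene terminus bonds to the enone β-carbon, suprafacial addition fixes the cis ring fusion and the catalyst shields one enone face to set C-3a and C-7a.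

Step 3
Reactants: 4 (3aR,7aR)-4,4-dimethyl-5-(triisopropylsilyloxy)-2,3,3a,4,7,7a-hexahydro-1H-inden-1-one
Product: 5 (3aR,7aR)-4,4-dimethyl-5,6-methano-5-(triisopropylsilyloxy)octahydro-1H-inden-1-one (cyclopropane configuration unassigned)
Conditions: Et2Zn, CH2I2, CH2Cl2, 0 °C
Reagents that add atoms: diiodomethane ICI
Why: Simmons–Smith cyclopropanation (Furukawa modification) should take the electron-rich silyl enol ether and leave the ketone; the cyclopropane stereocenters are erased again in step 7.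

Step 4
Reactants: 5 (3aR,7aR)-4,4-dimethyl-5,6-methano-5-(triisopropylsilyloxy)octahydro-1H-inden-1-one
Product: 6 (3aR,7aR)-4,4-dimethyl-1-methylidene-5,6-methano-5-(triisopropylsilyloxy)octahydro-1H-indene
Conditions: Ph3PCH3Br, KOtBu, THF, 0 °C → rt
Reagents that add atoms: methyltriphenylphosphonium bromide C[P+](c1ccccc1)(c1ccccc1)c1ccccc1.[Br-]
Why: Wittig methylenation of the unhindered cyclopentanone; the cis ring fusion next to the carbonyl is the more stable one and should be kept.

Step 5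
Reactants: 6 (3aR,7aR)-4,4-dimethyl-1-methylidene-5,6-methano-5-(triisopropylsilyloxy)octahydro-1H-indene
Product: 7 (1R,3aR,7aR)-1,4,4-trimethyl-5,6-methano-5-(triisopropylsilyloxy)octahydro-1H-inden-1-ol
Conditions: Mn(dpm)3 (dpm = dipivaloylmethanate, 10 mol %), PhSiH3, O2 (1 atm), i-PrOH/CH2Cl2, 0 °C
Reagents that add atoms: dioxygen O=O
Why: Mukaiyama hydration (hydrogen-atom transfer, then O2 capture): the tertiary cyclopentyl radical should be trapped on the convex face, anti to the vicinal C-7a–C-7 bond, which places the hydroxyl cis to the ring-fusion hydrogens and the new methyl on the concave face.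

Step 6
Reactants: 7 (1R,3aR,7aR)-1,4,4-trimethyl-5,6-methano-5-(triisopropylsilyloxy)octahydro-1H-inden-1-ol
Product: 8 (1R,3aR,7aR)-1-(tert-butyldimethylsilyloxy)-1,4,4-trimethyl-5,6-methano-5-(triisopropylsilyloxy)octahydro-1H-indene
Conditions: TBSOTf, 2,6-lutidine, CH2Cl2, 0 °C
Reagents that add atoms: tert-butyldimethylsilyl trifluoromethanesulfonate CC(C)(C)[Si](C)(C)OS(=O)(=O)C(F)(F)F
Why: Silyl triflate silylation of a tertiary alcohol; the protecting group is needed for the later enolate alkylation and bromination.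

Step 7
Reactants: 8 (1R,3aR,7aR)-1-(tert-butyldimethylsilyloxy)-1,4,4-trimethyl-5,6-methano-5-(triisopropylsilyloxy)octahydro-1H-indene
Product: 10 (1R,3aR,8aR)-1-(tert-butyldimethylsilyloxy)-1,4,4-trimethyl-2,3,3a,4,8,8a-hexahydroazulen-5(1H)-one, via β-chloro ketone 9 (not isolated)
Conditions: FeCl3, DMF, 0 °C → rt; then NaOAc, MeOH, reflux
Reagents that add atoms: none
Why: Saegusa–Ito ring expansion: one-electron oxidation of the siloxycyclopropane opens the internal bond to the β-chloro cycloheptanone, and loss of HCl gives the enone with the inserted carbon next to the carbonyl.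

Step 8
Reactants: 10 (1R,3aR,8aR)-1-(tert-butyldimethylsilyloxy)-1,4,4-trimethyl-2,3,3a,4,8,8a-hexahydroazulen-5(1H)-one
Product: 12 (1R,3aR,6R,8aR)-1-(tert-butyldimethylsilyloxy)-1,4,4,6-tetramethyloctahydroazulen-5(1H)-one, via lithium enolate 11 (not isolated)
Conditions: Li, NH3 (l), THF, t-BuOH (1 equiv), −78 °C; then MeI, −78 → −33 °C
Reagents that add atoms: iodomethane CI
Why: Birch-type reductive alkylation gives the only possible enolate, and methylation should occur on the convex face, away from the folded five-membered ring and its concave-face C-1 methyl, so that the C-6 methyl ends up cis to the ring-fusion hydrogens.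

Step 9
Reactants: 12 (1R,3aR,6R,8aR)-1-(tert-butyldimethylsilyloxy)-1,4,4,6-tetramethyloctahydroazulen-5(1H)-one
Product: 13 (1R,3aR,6R,8aR)-1-(tert-butyldimethylsilyloxy)-5-ethenyl-1,4,4,6-tetramethyldecahydroazulen-5-ol (C-5 epimers)
Conditions: CH2=CHMgBr, CeCl3, THF, −78 → 0 °C
Reagents that add atoms: vinylmagnesium bromide C=C[Mg]Br
Why: Organocerium addition to a hindered enolisable ketone should suppress enolisation at C-6; the carbinol configuration is irrelevant because it is lost in step 10.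

Step 10
Reactants: 13 (1R,3aR,6R,8aR)-1-(tert-butyldimethylsilyloxy)-5-ethenyl-1,4,4,6-tetramethyldecahydroazulen-5-ol
Product: 14 tert-butyl{[(1R,3aR,5E,6R,8aR)-5-(2-bromoethylidene)-1,4,4,6-tetramethyldecahydroazulen-1-yl]oxy}dimethylsilane
Conditions: PBr3, pyridine (cat.), Et2O, −20 → 0 °C
Reagents that add atoms: phosphorus tribromide BrP(Br)Br
Why: SN2′ bromination of a tertiary vinyl carbinol with allylic transposition; the equilibrating allylic bromide should settle in the (E) geometry with CH2Br syn to C-6 and away from the quaternary C-4.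

**Oxepane–cyclohexane half (steps 11–17)**

Step 11
Reactants: 15 4-methoxy-2-methylphenol
Product: 16 4,4-dimethoxy-2-methylcyclohexa-2,5-dien-1-one
Conditions: PhI(OAc)2, MeOH, 0 °C
Reagents that add atoms: methanol CO
Why: Oxidative dearomatisation of a p-methoxyphenol by a hypervalent iodine reagent in methanol gives the quinone monoketal.

Step 12
Reactants: 16 4,4-dimethoxy-2-methylcyclohexa-2,5-dien-1-one
Product: 17 4,4-dimethoxy-2-methylcyclohex-2-en-1-one
Conditions: H2 (1 atm), RhCl(PPh3)3 (5 mol %), benzene, rt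
Reagents that add atoms: none
Why: Homogeneous hydrogenation should reduce the disubstituted double bond and spare the trisubstituted, methyl-bearing one.

Step 13
Reactants: 17 4,4-dimethoxy-2-methylcyclohex-2-en-1-one
Product: 18 (1R)-4,4-dimethoxy-2-methylcyclohex-2-en-1-ol
Conditions: (S)-2-methyl-CBS-oxazaborolidine (10 mol %), BH3·SMe2, THF, −30 °C
Reagents that add atoms: none
Why: Corey–Bakshi–Shibata reduction in which the α-methyl alkenyl flank acts as the large group, so the (S)-catalyst should give the (R)-allylic alcohol that becomes C-9a.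

Step 14
Reactants: 18 (1R)-4,4-dimethoxy-2-methylcyclohex-2-en-1-ol
Product: 19 (4R)-4-hydroxy-3-methylcyclohex-2-en-1-one
Conditions: oxalic acid, THF/H2O, 0 °C → rt
Reagents that add atoms: water O
Why: Mild acid hydrolysis of the dimethyl ketal unmasks the enone without ionising the carbinol.

Step 15
Reactants: 19 (4R)-4-hydroxy-3-methylcyclohex-2-en-1-one; 20 2,2-dimethyloxirane
Product: 21 (4R)-4-[(1-hydroxy-2-methylpropan-2-yl)oxy]-3-methylcyclohex-2-en-1-one
Conditions: 20 (5 equiv), BF3·OEt2 (10 mol %), CH2Cl2, −40 → −20 °C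
Reagents that add atoms: none
Why: Lewis-acid-catalysed epoxide alcoholysis, in which the alcohol attacks the tertiary, cation-stabilised epoxide carbon to give the tertiary ether; the carbinol stereocenter reacts only through oxygen and is untouched.

Step 16
Reactants: 21 (4R)-4-[(1-hydroxy-2-methylpropan-2-yl)oxy]-3-methylcyclohex-2-en-1-one
Product: 22 2-methyl-2-{[(1R)-2-methyl-4-oxocyclohex-2-en-1-yl]oxy}propanal
Conditions: Dess–Martin periodinane, NaHCO3, CH2Cl2, 0 °C → rt
Reagents that add atoms: none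
Why: Dess–Martin oxidation of the primary alcohol to an aldehyde that has no α-hydrogen and cannot enolise.

Step 17
Reactants: 22 2-methyl-2-{[(1R)-2-methyl-4-oxocyclohex-2-en-1-yl]oxy}propanal
Product: 24 trimethyl({(3R,4R)-3-ethenyl-3-methyl-4-[(2-methyl-3-(trimethylsilyloxy)pent-4-en-2-yl)oxy]cyclohex-1-en-1-yl}oxy)silane (epimers at the side-chain carbinol carbon), via bromomagnesium alkoxide 23 (not isolated)
Conditions: CH2=CHMgBr (3.5 equiv), CuBr·SMe2 (10 mol %), TMSCl (4 equiv), HMPA, THF, −78 → −40 °C; Et3N, pentane, filtration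
Reagents that add atoms: vinylmagnesium bromide C=C[Mg]Br; chlorotrimethylsilane C[Si](C)(C)Cl
Why: Vinylmagnesium bromide first adds to the non-enolisable aldehyde (the later C-3–C-4 bond) to give alkoxide 23, then the vinylcopper species formed with CuBr·SMe2 adds 1,4 to the β-methyl enone (the later C-5–C-5a bond) and the enolate is silylated as it forms. The closest known reaction types are Grignard addition to an aldehyde and the chlorosilane-accelerated copper-catalysed conjugate addition of Grignard reagents to β,β-disubstituted cyclohexenones. No ring is closed here; both carbons of the C-4–C-5 bridge arrive as vinyl groups that step 19 joins by ring-closing metathesis. The quaternary stereocenter C-5a is set by attack anti to the bulky γ-alkoxy substituent at C-9a, which puts the vinyl group trans to oxygen and so fixes the trans ring fusion; C-3 forms without control and is corrected in steps 23 and 24. The step needs 1,4- over 1,2-selectivity at the enone (copper catalysis, TMSCl and HMPA at low temperature) and must avoid aldol closure between enolate and aldehyde (the aldehyde is consumed first and the enolate is trapped on oxygen).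

**Union and completion (steps 18–25)**

Step 18
Reactants: 24 trimethyl({(3R,4R)-3-ethenyl-3-methyl-4-[(2-methyl-3-(trimethylsilyloxy)pent-4-en-2-yl)oxy]cyclohex-1-en-1-yl}oxy)silane; 14 tert-butyl{[(1R,3aR,5E,6R,8aR)-5-(2-bromoethylidene)-1,4,4,6-tetramethyldecahydroazulen-1-yl]oxy}dimethylsilane
Product: 26 (3R,4R)-2-SC-3-ethenyl-3-methyl-4-{[2-methyl-3-(trimethylsilyloxy)pent-4-en-2-yl]oxy}cyclohexan-1-one (epimers at C-2 and at the silyloxy carbon), via lithium enolate 25 (not isolated)
Conditions: MeLi (1.05 equiv), THF, 0 °C; then HMPA, 14, −78 → −20 °C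
Reagents that add atoms: none
Why: Methyllithium cleaves the silyl enol ether to the regiodefined lithium enolate, which is alkylated (SN2) at the primary allylic bromide; the C-2 configuration is not relied on and is corrected in step 20.

Step 19
Reactants: 26 (3R,4R)-2-SC-3-ethenyl-3-methyl-4-{[2-methyl-3-(trimethylsilyloxy)pent-4-en-2-yl]oxy}cyclohexan-1-one
Product: 27 (5aR,9aR)-6-SC-2,2,5a-trimethyl-3-(trimethylsilyloxy)-2,3,5a,6,8,9-hexahydro-1-benzoxepin-7(9aH)-one (epimers at C-3 and C-6)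
Conditions: second-generation Grubbs catalyst (5 mol %), toluene, 80 °C
Reagents that add atoms: none
Why: Ring-closing metathesis of the two vinyl groups, held trans-diequatorial on the cyclohexanone and biased by the gem-dimethyl group, closes the seven-membered oxepene (C-4=C-5); the hindered trisubstituted alkene of SC should stay inert.

Step 20
Reactants: 27 (5aR,9aR)-6-SC-2,2,5a-trimethyl-3-(trimethylsilyloxy)-2,3,5a,6,8,9-hexahydro-1-benzoxepin-7(9aH)-one
Product: 28 (5aR,6R,9aR)-6-SC-3-hydroxy-2,2,5a-trimethyl-2,3,5a,6,8,9-hexahydro-1-benzoxepin-7(9aH)-one (C-3 epimers)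
Conditions: NaOMe (0.3 equiv), MeOH, rt
Reagents that add atoms: none
Why: Methoxide removes the trimethylsilyl ether and equilibrates C-6 next to the ketone to the thermodynamic isomer, with the side chain equatorial and cis to the axial C-5a methyl of the locked trans-fused bicycle.

Step 21
Reactants: 28 (5aR,6R,9aR)-6-SC-3-hydroxy-2,2,5a-trimethyl-2,3,5a,6,8,9-hexahydro-1-benzoxepin-7(9aH)-one
Product: 29 (5aR,6R,7S,9aR)-6-SC-2,2,5a,7-tetramethyl-2,3,5a,6,7,8,9,9a-octahydro-1-benzoxepine-3,7-diol (C-3 epimers)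
Conditions: MeLi (4 equiv), CeCl3, THF, −78 °C
Reagents that add atoms: methyllithium [Li]C
Why: Organocerium methyl addition to the hindered ketone; the axial approach is blocked by the syn-axial C-5a methyl, so methyl should enter equatorially and give the axial tertiary alcohol (7S).

Step 22
Reactants: 29 (5aR,6R,7S,9aR)-6-SC-2,2,5a,7-tetramethyl-2,3,5a,6,7,8,9,9a-octahydro-1-benzoxepine-3,7-diol
Product: 30 (5aR,6R,7S,9aR)-6-SC-2,2,5a,7-tetramethyldecahydro-1-benzoxepine-3,7-diol (C-3 epimers)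
Conditions: H2 (1 atm), RhCl(PPh3)3 (10 mol %), benzene/EtOH, rt
Reagents that add atoms: none
Why: Homogeneous hydrogenation should take the cis-disubstituted ring alkene and leave the hindered trisubstituted exocyclic alkene.

Step 23
Reactants: 30 (5aR,6R,7S,9aR)-6-SC-2,2,5a,7-tetramethyldecahydro-1-benzoxepine-3,7-diol
Product: 31 (5aR,6R,7S,9aR)-6-SC-7-hydroxy-2,2,5a,7-tetramethyloctahydro-1-benzoxepin-3(2H)-one
Conditions: Dess–Martin periodinane, NaHCO3, CH2Cl2, 0 °C → rt
Reagents that add atoms: none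
Why: Dess–Martin oxidation of the only secondary alcohol converges both C-3 epimers on one ketone; the tertiary alcohol cannot be oxidised.

Step 24
Reactants: 31 (5aR,6R,7S,9aR)-6-SC-7-hydroxy-2,2,5a,7-tetramethyloctahydro-1-benzoxepin-3(2H)-one
Product: 32 (3R,5aR,6R,7S,9aR)-6-SC-2,2,5a,7-tetramethyldecahydro-1-benzoxepine-3,7-diol
Conditions: (S)-2-methyl-CBS-oxazaborolidine (20 mol %), catecholborane, toluene, −78 → −40 °C
Reagents that add atoms: none
Why: Corey–Bakshi–Shibata reduction under catalyst control, with the quaternary C-2 as the large and the C-4 methylene as the small flank, should give the (3R)-alcohol; catecholborane spares the alkene.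

Step 25
Reactants: 32 (3R,5aR,6R,7S,9aR)-6-SC-2,2,5a,7-tetramethyldecahydro-1-benzoxepine-3,7-diol
Product: 33 (3R,5aR,6R,7S,9aR)-6-{(2E)-2-[(1R,3aR,6R,8aR)-1-hydroxy-1,4,4,6-tetramethyloctahydroazulen-5(1H)-ylidene]ethyl}-2,2,5a,7-tetramethyldecahydro-1-benzoxepine-3,7-diol
Conditions: TBAF, THF, 50 °C
Reagents that add atoms: none
Why: Fluoride cleavage of the tertiary silyl ether liberates the last hydroxyl and gives the target.

**Compound list**

1 | 4-methylpent-1-en-3-one | CC(C)C(=O)C=C | starting material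
2 | 4-methyl-3-(triisopropylsilyloxy)penta-1,3-diene | C=CC(O[Si](C(C)C)(C(C)C)C(C)C)=C(C)C | intermediate
3 | cyclopent-2-en-1-one | O=C1C=CCC1 | starting material
4 | (3aR,7aR)-4,4-dimethyl-5-(triisopropylsilyloxy)-2,3,3a,4,7,7a-hexahydro-1H-inden-1-one | O=C1CC[C@@H]2[C@H]1CC=C(O[Si](C(C)C)(C(C)C)C(C)C)C2(C)C | intermediate
5 | (3aR,7aR)-4,4-dimethyl-5,6-methano-5-(triisopropylsilyloxy)octahydro-1H-inden-1-one | O=C1CC[C@@H]2[C@H]1CC3CC3(O[Si](C(C)C)(C(C)C)C(C)C)C2(C)C | intermediate
6 | (3aR,7aR)-4,4-dimethyl-1-methylidene-5,6-methano-5-(triisopropylsilyloxy)octahydro-1H-indene | C=C1CC[C@@H]2[C@H]1CC3CC3(O[Si](C(C)C)(C(C)C)C(C)C)C2(C)C | intermediate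
7 | (1R,3aR,7aR)-1,4,4-trimethyl-5,6-methano-5-(triisopropylsilyloxy)octahydro-1H-inden-1-ol | C[C@@]1(O)CC[C@@H]2[C@H]1CC3CC3(O[Si](C(C)C)(C(C)C)C(C)C)C2(C)C | intermediate
8 | tert-butyldimethylsilyl ether of 7 | C[C@@]1(O[Si](C)(C)C(C)(C)C)CC[C@@H]2[C@H]1CC3CC3(O[Si](C(C)C)(C(C)C)C(C)C)C2(C)C | intermediate
9 | (1R,3aR,8aR)-1-(tert-butyldimethylsilyloxy)-7-chloro-1,4,4-trimethyloctahydroazulen-5(1H)-one (not isolated) | C[C@@]1(O[Si](C)(C)C(C)(C)C)CC[C@@H]2[C@H]1CC(Cl)CC(=O)C2(C)C | intermediate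
10 | (1R,3aR,8aR)-1-(tert-butyldimethylsilyloxy)-1,4,4-trimethyl-2,3,3a,4,8,8a-hexahydroazulen-5(1H)-one | C[C@@]1(O[Si](C)(C)C(C)(C)C)CC[C@@H]2[C@H]1CC=CC(=O)C2(C)C | intermediate
11 | lithium enolate from reduction of 10 (not isolated) | C[C@@]1(O[Si](C)(C)C(C)(C)C)CC[C@@H]2[C@H]1CCC=C([O-])C2(C)C.[Li+] | intermediate
12 | (1R,3aR,6R,8aR)-1-(tert-butyldimethylsilyloxy)-1,4,4,6-tetramethyloctahydroazulen-5(1H)-one | C[C@@]1(O[Si](C)(C)C(C)(C)C)CC[C@@H]2[C@H]1CC[C@@H](C)C(=O)C2(C)C | intermediate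
13 | (1R,3aR,6R,8aR)-1-(tert-butyldimethylsilyloxy)-5-ethenyl-1,4,4,6-tetramethyldecahydroazulen-5-ol (C-5 epimers) | C[C@@]1(O[Si](C)(C)C(C)(C)C)CC[C@@H]2[C@H]1CC[C@@H](C)C(O)(C=C)C2(C)C | intermediate
14 | tert-butyl{[(1R,3aR,5E,6R,8aR)-5-(2-bromoethylidene)-1,4,4,6-tetramethyldecahydroazulen-1-yl]oxy}dimethylsilane | C[C@@H]1CC[C@@H]2[C@@H](CC[C@@]2(C)O[Si](C)(C)C(C)(C)C)C(C)(C)/C1=C/CBr | intermediate
15 | 4-methoxy-2-methylphenol | COc1ccc(O)c(C)c1 | starting material
16 | 4,4-dimethoxy-2-methylcyclohexa-2,5-dien-1-one | COC1(OC)C=CC(=O)C(C)=C1 | intermediate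
17 | 4,4-dimethoxy-2-methylcyclohex-2-en-1-one | COC1(OC)CCC(=O)C(C)=C1 | intermediate
18 | (1R)-4,4-dimethoxy-2-methylcyclohex-2-en-1-ol | O[C@@H]1CCC(OC)(OC)C=C1C | intermediate
19 | (4R)-4-hydroxy-3-methylcyclohex-2-en-1-one | O[C@@H]1CCC(=O)C=C1C | intermediate
20 | 2,2-dimethyloxirane | CC1(C)CO1 | starting material
21 | (4R)-4-[(1-hydroxy-2-methylpropan-2-yl)oxy]-3-methylcyclohex-2-en-1-one | OCC(C)(C)O[C@@H]1CCC(=O)C=C1C | intermediate
22 | 2-methyl-2-{[(1R)-2-methyl-4-oxocyclohex-2-en-1-yl]oxy}propanal | O=CC(C)(C)O[C@@H]1CCC(=O)C=C1C | intermediate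
23 | bromomagnesium alkoxide of the aldehyde vinylation product (not isolated; carbinol epimers) | C=CC(O[Mg]Br)C(C)(C)O[C@@H]1CCC(=O)C=C1C | intermediate
24 | trimethyl({(3R,4R)-3-ethenyl-3-methyl-4-[(2-methyl-3-(trimethylsilyloxy)pent-4-en-2-yl)oxy]cyclohex-1-en-1-yl}oxy)silane (carbinol epimers) | C=CC(O[Si](C)(C)C)C(C)(C)O[C@@H]1CCC(O[Si](C)(C)C)=C[C@@]1(C)C=C | intermediate
25 | lithium enolate from 24 (not isolated) | C=CC(O[Si](C)(C)C)C(C)(C)O[C@@H]1CCC([O-])=C[C@@]1(C)C=C.[Li+] | intermediate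
26 | (3R,4R)-2-SC-3-ethenyl-3-methyl-4-{[2-methyl-3-(trimethylsilyloxy)pent-4-en-2-yl]oxy}cyclohexan-1-one (epimers at C-2 and at the silyloxy carbon) | C[C@@H]1CC[C@@H]2[C@@H](CC[C@@]2(C)O[Si](C)(C)C(C)(C)C)C(C)(C)/C1=C/CC1C(=O)CC[C@@H](OC(C)(C)C(O[Si](C)(C)C)C=C)[C@]1(C)C=C | intermediate
27 | (5aR,9aR)-6-SC-2,2,5a-trimethyl-3-(trimethylsilyloxy)-2,3,5a,6,8,9-hexahydro-1-benzoxepin-7(9aH)-one (epimers at C-3 and C-6) | C[C@@H]1CC[C@@H]2[C@@H](CC[C@@]2(C)O[Si](C)(C)C(C)(C)C)C(C)(C)/C1=C/CC1[C@@]2(C)C=CC(O[Si](C)(C)C)C(C)(C)O[C@@H]2CCC1=O | intermediate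
28 | (5aR,6R,9aR)-6-SC-3-hydroxy-2,2,5a-trimethyl-2,3,5a,6,8,9-hexahydro-1-benzoxepin-7(9aH)-one (C-3 epimers) | C[C@@H]1CC[C@@H]2[C@@H](CC[C@@]2(C)O[Si](C)(C)C(C)(C)C)C(C)(C)/C1=C/C[C@@H]1[C@@]2(C)C=CC(O)C(C)(C)O[C@@H]2CCC1=O | intermediate
29 | (5aR,6R,7S,9aR)-6-SC-2,2,5a,7-tetramethyl-2,3,5a,6,7,8,9,9a-octahydro-1-benzoxepine-3,7-diol (C-3 epimers) | C[C@@H]1CC[C@@H]2[C@@H](CC[C@@]2(C)O[Si](C)(C)C(C)(C)C)C(C)(C)/C1=C/C[C@@H]1[C@@]2(C)C=CC(O)C(C)(C)O[C@@H]2CC[C@]1(C)O | intermediate
30 | (5aR,6R,7S,9aR)-6-SC-2,2,5a,7-tetramethyldecahydro-1-benzoxepine-3,7-diol (C-3 epimers) | C[C@@H]1CC[C@@H]2[C@@H](CC[C@@]2(C)O[Si](C)(C)C(C)(C)C)C(C)(C)/C1=C/C[C@@H]1[C@@]2(C)CCC(O)C(C)(C)O[C@@H]2CC[C@]1(C)O | intermediate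
31 | (5aR,6R,7S,9aR)-6-SC-7-hydroxy-2,2,5a,7-tetramethyloctahydro-1-benzoxepin-3(2H)-one | C[C@@H]1CC[C@@H]2[C@@H](CC[C@@]2(C)O[Si](C)(C)C(C)(C)C)C(C)(C)/C1=C/C[C@@H]1[C@@]2(C)CCC(=O)C(C)(C)O[C@@H]2CC[C@]1(C)O | intermediate
32 | (3R,5aR,6R,7S,9aR)-6-SC-2,2,5a,7-tetramethyldecahydro-1-benzoxepine-3,7-diol | C[C@@H]1CC[C@@H]2[C@@H](CC[C@@]2(C)O[Si](C)(C)C(C)(C)C)C(C)(C)/C1=C/C[C@@H]1[C@@]2(C)CC[C@@H](O)C(C)(C)O[C@@H]2CC[C@]1(C)O | intermediate
33 | (3R,5aR,6R,7S,9aR)-6-{(2E)-2-[(1R,3aR,6R,8aR)-1-hydroxy-1,4,4,6-tetramethyloctahydroazulen-5(1H)-ylidene]ethyl}-2,2,5a,7-tetramethyldecahydro-1-benzoxepine-3,7-diol | C[C@@H]1CC[C@@H]2[C@@H](CC[C@@]2(C)O)C(C)(C)/C1=C/C[C@@H]1[C@@]2(C)CC[C@@H](O)C(C)(C)O[C@@H]2CC[C@]1(C)O | target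

Total step count: 25
Longest linear sequence: 18 steps (steps 1–10, then 18–25)

**Steps most likely to fail**

1. Step 2. The cycloaddition may stall because the nucleophilic diene terminus is fully substituted and disfavours the reactive conformer, and the catalyst may discriminate the enone faces poorly. The fallback sets out from 2 and 3 and comes back at 4. An achiral Lewis acid (EtAlCl2, CH2Cl2, −78 °C) promotes the cycloaddition to the racemic cis-adduct F1. NaBH4 then reduces the cyclopentanone from the convex face to the racemic alcohol F2. Lipase-catalysed acetylation with vinyl acetate (kinetic resolution) leaves the alcohol of the (3aR,7aR) series F3 and converts its enantiomer into the acetate F4. Dess–Martin oxidation of F3 returns 4 as a single enantiomer.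

2. Step 15. Oligomerisation or rearrangement of the activated epoxide, and acid-induced dehydration of the γ-hydroxy enone, may outrun ether formation. The fallback sets out from 18 and comes back at 22. Alkoxymercuration of 3,3-dimethoxy-2-methylprop-1-ene with alcohol 18 (Hg(OCOCF3)2, CH2Cl2) gives the organomercurial F5, which is reduced in the same flask (NaBH4, NaOH) to the tertiary ether F6. Aqueous oxalic acid then unmasks both carbonyl groups and gives 22, so that steps 14 to 16 are replaced.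

3. Step 17. Site selectivity may be lost (1,2-addition to the enone carbonyl), or the alkoxide and enolate intermediates may close onto the enone or the aldehyde (oxa-Michael or aldol) before they are silylated. The fallback sets out from 22 and comes back at 24, making the two bonds in separate operations. Vinylmagnesium bromide (1.05 equiv, −78 °C), followed by TMSCl and imidazole, gives the silyl-protected allylic alcohol F7. Lithium divinylcuprate with TMSCl then performs the conjugate addition anti to the ether substituent and returns 24.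

Further compounds
F1 | step 2 | racemic cis-4,4-dimethyl-5-(triisopropylsilyloxy)-2,3,3a,4,7,7a-hexahydro-1H-inden-1-one | O=C1CCC2C1CC=C(O[Si](C(C)C)(C(C)C)C(C)C)C2(C)C
F2 | step 2 | racemic cis-4,4-dimethyl-5-(triisopropylsilyloxy)-2,3,3a,4,7,7a-hexahydro-1H-inden-1-ol (hydroxyl on the concave face) | OC1CCC2C1CC=C(O[Si](C(C)C)(C(C)C)C(C)C)C2(C)C
F3 | step 2 | resolved alcohol of the (3aR,7aR) series | O[C@H]1CC[C@@H]2[C@H]1CC=C(O[Si](C(C)C)(C(C)C)C(C)C)C2(C)C
F4 | step 2 | acetate of the enantiomeric alcohol | CC(=O)O[C@@H]1CC[C@H]2[C@@H]1CC=C(O[Si](C(C)C)(C(C)C)C(C)C)C2(C)C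
F5 | step 15 | organomercurial trifluoroacetate from alkoxymercuration of 3,3-dimethoxy-2-methylprop-1-ene with 18 | COC(OC)C(C)(C[Hg]OC(=O)C(F)(F)F)O[C@@H]1CCC(OC)(OC)C=C1C
F6 | step 15 | (1R)-1-[(1,1-dimethoxy-2-methylpropan-2-yl)oxy]-4,4-dimethoxy-2-methylcyclohex-2-ene | COC(OC)C(C)(C)O[C@@H]1CCC(OC)(OC)C=C1C
F7 | step 17 | (4R)-3-methyl-4-{[2-methyl-3-(trimethylsilyloxy)pent-4-en-2-yl]oxy}cyclohex-2-en-1-one (carbinol epimers) | C=CC(O[Si](C)(C)C)C(C)(C)O[C@@H]1CCC(=O)C=C1C
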